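starting material 0.81 M; reagent 2.43 M; scavenger 0.243 M; free catalyst 16 mM

1. apparent order in free catalyst when 30% of the starting material are converted (percent change of the rate of making product for one percent more free catalyst charged)

- amounts and yields of released group count idle adduct too
- charge of starting material (flask): 0.81 M

    starting material + catalyst intermediate A ⇌ catalyst intermediate B (K1 = 0.73 /M, k1 = 141 /M/h)
    reagent + released group ⇌ idle adduct, settled at all times (K2 = 5.5 /M)
    catalyst intermediate B ⇌ released group + catalyst intermediate C (K3 = 1.1 M, k3 = 9.97 /h)
    reagent + free catalyst ⇌ catalyst intermediate A (K4 = 0.163 /M, k4 = 0.708 /M/h)
    catalyst intermediate C ⇌ free catalyst + product (K5 = 0.87 M, k5 = 11.9 /h)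
    scavenger + released group → scavenged by-product (k6 = 2.48 /M/h)

- The easy step is a count. Converting 30% of the starting material, with the catalyst charged at 1.98% of that charge, takes 15.2 rounds per catalyst: the turnover number at the mark, converted fraction over catalyst fraction.
- The neighbouring flask has twice the free catalyst, 0.0320 M, and needs 7.60 rounds per catalyst for the same conversion.
- Each catalyst step has one catalyst form on its left, so the split among the forms follows the composition of the flask, not the catalyst charge.
- The catalyst forms carry a share of the starting material far below the conversion looked at, so both flasks should hold nearly one composition at the mark.
- Each catalyst then works like its neighbour. That is the zero of the scale: order one, and a time factor of 0.5 for the neighbouring flask.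
- The scavenger step contains no catalyst and keeps its own clock, so the zero is approximate. The hand reckoning stops here and commits to order one.
- The forecast gives 0.98, range 0.93 to 1, a little below that order, on the ground: “The catalyst charge is tiny next to the substrates”.
- The simulated flask gives an apparent order of 0.97, a little below the zero of the scale.

- This flask makes its 15.2 rounds in 27.6 h, on average 1.82 h per round. The flask with twice the free catalyst reaches the mark in 0.503 of that time, so half the rounds take 1.83 h each: the count moved and the pace stayed. The pace is the thing to watch. Its answer to the reagent is shaped in part by the binding of reagent and released group into idle adduct: this flask shows an apparent order in reagent of 0.95 at the mark, and the same flask without that binding shows 1.7.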